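**Plan**

- Retrosyn­thesis: the pyranone is opened at O2–C3 and the acetyl-derived C3 unit is removed (C3–C4), giving a homophthalic acid. C4–C4a and C1–C8a are then cut together, back to a ring A bromide and dimethyl malonate. Last, the bond between the bridging CH2 and ring B is cut.
- Enabling feature: C4a and C8a are neighbours on ring A (the benzo ring of the isocoumarin) and C8a lies beside the C8 methoxy group. A C4a–C8a aryne is therefore polarized to take a carbon nucleophile at C4a and leave the anion at C8a, next to the incoming ester carbonyl.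
- Forward: ring A (a bromo aldehyde) and ring B (an aryl bromide) are made separately and joined by aryllithium addition and ionic reduction to the diarylmethane. The malonate is then inserted into the aryne. The pyranone ring closes last, after acetylation at C4, decarboxylation and enol lactonization.
- Stereochemistry: the target is achiral. The one carbinol stereocentre met on the way is racemic and is removed in the following step.

Key step: step 9

Assumption: the two aromatic starting materials and dimethyl malonate are taken as purchasable; locants C1 to C8a are those of the isocoumarin of the target and are used for ring A throughout.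

**Route**

Step 1
Reactants: 1 2-bromo-4,6-dimethoxybenzaldehyde
Product: 2 2-bromo-6-hydroxy-4-methoxybenzaldehyde
Conditions: BCl3, CH2Cl2, −78 to 0 °C; H2O
Reagents that add atoms: none
Why: Chelation-controlled Lewis-acid ether cleavage, in which BCl3 bridges the aldehyde oxygen and the only ortho methoxy group and removes that methyl alone, so the para methoxy group (the future C8 OMe) stays.

Step 2
Reactants: 2 2-bromo-6-hydroxy-4-methoxybenzaldehyde
Product: 3 2-bromo-4-methoxy-6-(triisopropylsilyloxy)benzaldehyde
Conditions: i-Pr3SiOTf, 2,6-lutidine, CH2Cl2, 0 °C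
Reagents that add atoms: triisopropylsilyl trifluoromethanesulfonate, CC(C)[Si](OS(=O)(=O)C(F)(F)F)(C(C)C)C(C)C
Why: Silyl ether formation with a silyl triflate and a hindered pyridine base, reactive enough for a hydrogen-bonded salicylaldehyde phenol; the bulky group is chosen because it neither directs nor permits lithiation at the neighbouring C7 later.

Step 3
Reactants: 4 methyl 3-hydroxy-5-methoxybenzoate
Product: 5 methyl 3-methoxy-5-(triisopropylsilyloxy)benzoate
Conditions: i-Pr3SiCl, imidazole, DMF, rt
Reagents that add atoms: chlorotriisopropylsilane, CC(C)[Si](Cl)(C(C)C)C(C)C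
Why: Standard imidazole-promoted silylation of an unhindered phenol.

Step 4
Reactants: 5 methyl 3-methoxy-5-(triisopropylsilyloxy)benzoate
Product: 6 [3-methoxy-5-(triisopropylsilyloxy)phenyl]methanol
Conditions: i-Bu2AlH, CH2Cl2, −78 to 0 °C; aq. KNaC4H4O6
Reagents that add atoms: none
Why: Hydride reduction of a methyl ester to the primary benzylic alcohol, to which an aryl triisopropylsilyl ether is inert at low temperature.

Step 5
Reactants: 6 [3-methoxy-5-(triisopropylsilyloxy)phenyl]methanol
Product: 7 1-methoxy-3-(methoxymethyl)-5-(triisopropylsilyloxy)benzene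
Conditions: MeI, NaH, THF, 0 °C to rt (MeI present before NaH)
Reagents that add atoms: iodomethane, CI
Why: Williamson ether synthesis, with the alkoxide trapped by iodomethane as it forms and the bulk of the silyl group disfavouring silyl transfer from the phenol oxygen.

Step 6
Reactants: 7 1-methoxy-3-(methoxymethyl)-5-(triisopropylsilyloxy)benzene
Product: 8 2-bromo-1-methoxy-3-(methoxymethyl)-5-(triisopropylsilyloxy)benzene
Conditions: NBS, MeCN, 0 °C, dark
Reagents that add atoms: N-bromosuccinimide, O=C1CCC(=O)N1Br
Why: Electrophilic aromatic bromination; all three free positions are ortho or para to both oxygens, so the choice should fall on the carbon between OMe and CH2OMe, which is para to the silyloxy group and the only position not ortho to it.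

Step 7
Reactants: 8 2-bromo-1-methoxy-3-(methoxymethyl)-5-(triisopropylsilyloxy)benzene, 3 2-bromo-4-methoxy-6-(triisopropylsilyloxy)benzaldehyde
Product: 10 rac-[2-bromo-4-methoxy-6-(triisopropylsilyloxy)phenyl][2-methoxy-6-(methoxymethyl)-4-(triisopropylsilyloxy)phenyl]methanol, via ring B aryllithium 9 (not isolated)
Conditions: n-BuLi, THF, −78 °C; then 3, −78 °C; sat. aq. NH4Cl added at −78 °C
Reagents that add atoms: none
Why: Bromine–lithium exchange followed by 1,2-addition of the chelated aryllithium to the aldehyde, which outruns exchange at the hindered bromide of 3; the cold quench forestalls silyl migration to the new alkoxide, and the carbinol centre forms without control (racemic) and is erased in step 8.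

Step 8
Reactants: 10 rac-[2-bromo-4-methoxy-6-(triisopropylsilyloxy)phenyl][2-methoxy-6-(methoxymethyl)-4-(triisopropylsilyloxy)phenyl]methanol
Product: 11 2-{[2-bromo-4-methoxy-6-(triisopropylsilyloxy)phenyl]methyl}-1-methoxy-3-(methoxymethyl)-5-(triisopropylsilyloxy)benzene
Conditions: Et3SiH (excess, added first), CF3CO2H, CH2Cl2, −20 to 0 °C
Reagents that add atoms: none
Why: Ionic hydrogenation (Kursanov–Parnes): acid ionizes the doubly benzylic alcohol to a cation stabilized by ortho and para oxygens on both rings and the silane delivers hydride, whereas the CH2OMe group of ring B has its oxygen donors meta and should not ionize.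

Step 9
Reactants: 11 2-{[2-bromo-4-methoxy-6-(triisopropylsilyloxy)phenyl]methyl}-1-methoxy-3-(methoxymethyl)-5-(triisopropylsilyloxy)benzene, 12 dimethyl malonate
Product: 15 methyl 6-methoxy-2-(2-methoxy-2-oxoethyl)-3-{[2-methoxy-6-(methoxymethyl)-4-(triisopropylsilyloxy)phenyl]methyl}-4-(triisopropylsilyloxy)benzoate, via lithio dimethyl malonate 13 (not isolated), via ring A aryne 14 (not isolated)
Conditions: LiTMP (lithium 2,2,6,6-tetramethylpiperidide, from the amine and n-BuLi, about 4 equiv), 12 (2 equiv), THF, −78 °C; then 11, −78 °C to rt; sat. aq. NH4Cl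
Reagents that add atoms: none
Why: LiTMP removes the ring A hydrogen at C8a, which is flanked by the C4a bromine and the C8 methoxy group, and loss of LiBr gives the C4a–C8a aryne 14. Lithio malonate 13 adds at C4a, the aryne carbon remote from the methoxy group, because the inductive pull of that oxygen stabilizes the aryl anion developing at C8a; this anion attacks a malonate ester carbonyl (4-exo-trig) and the benzocyclobutenoxide fragments, leaving CO2Me on C8a and the CH2CO2Me enolate on C4a. The closest known reaction is the acyl-alkylation of arynes by malonates to give homophthalates, established for arynes generated from 3-bromoanisoles with a lithium amide. No ring of the target closes (the four-membered ring is transient) and no stereocentre forms. The step needs addition at C4a rather than C8a and deprotonation at C8a rather than C7: the C8 methoxy group polarizes the aryne toward C4a despite the neighbouring C5 benzyl group, and the bulky silyl ether at C6 shields C7 while any other aryllithium is drained through the irreversible loss of LiBr. An excess of 13 is kept so that intermolecular capture outruns attack of the ring B ether oxygens on the aryne.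

Step 10
Reactants: 15 methyl 6-methoxy-2-(2-methoxy-2-oxoethyl)-3-{[2-methoxy-6-(methoxymethyl)-4-(triisopropylsilyloxy)phenyl]methyl}-4-(triisopropylsilyloxy)benzoate
Product: 16 2-(carboxymethyl)-4-hydroxy-3-{[4-hydroxy-2-methoxy-6-(methoxymethyl)phenyl]methyl}-6-methoxybenzoic acid
Conditions: KOH, MeOH–H2O, reflux, argon; then 2 M HCl, 0 °C
Reagents that add atoms: potassium hydroxide, [K+].[OH-]
Why: Saponification of both esters (the hindered benzoate needs heat), under which hydroxide also cleaves the two aryl silyl ethers, so the phenols are released in the same operation.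

Step 11
Reactants: 16 2-(carboxymethyl)-4-hydroxy-3-{[4-hydroxy-2-methoxy-6-(methoxymethyl)phenyl]methyl}-6-methoxybenzoic acid
Product: 19 4-hydroxy-3-{[4-hydroxy-2-methoxy-6-(methoxymethyl)phenyl]methyl}-6-methoxy-2-(2-oxopropyl)benzoic acid, via cyclic anhydride diacetate 17 (not isolated), via C4-acetylated anhydride 18 (not isolated)
Conditions: Ac2O, pyridine, 0 °C to rt; then 2 M NaOH, THF–H2O, rt to 40 °C; then 2 M HCl to pH 2
Reagents that add atoms: acetic anhydride, CC(=O)OC(C)=O; sodium hydroxide, [Na+].[OH-]
Why: Dakin–West-type acylation of a homophthalic acid: Ac2O closes the anhydride and acetylates both phenols, pyridine enolizes the acidic C4 methylene for C-acetylation, and alkaline hydrolysis opens the anhydride and removes the aryl acetates so that the β-keto acid loses CO2 on acidification, leaving C3 and its methyl group in place.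

Step 12
Reactants: 19 4-hydroxy-3-{[4-hydroxy-2-methoxy-6-(methoxymethyl)phenyl]methyl}-6-methoxy-2-(2-oxopropyl)benzoic acid
Product: 20 6-hydroxy-5-{[4-hydroxy-2-methoxy-6-(methoxymethyl)phenyl]methyl}-8-methoxy-3-methyl-1H-isochromen-1-one
Conditions: TsOH·H2O (10 mol %), PhMe–1,4-dioxane, reflux, Dean–Stark trap
Reagents that add atoms: none
Why: Acid-catalysed enol lactonization: the carboxyl oxygen adds to the protonated ketone (6-exo-trig) and the lactol dehydrates across C3–C4 to the pyranone, driven by removal of water and leaving the phenols free.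

**Compound list**

1 | 2-bromo-4,6-dimethoxybenzaldehyde | COc1cc(OC)c(C=O)c(Br)c1 | starting material
2 | 2-bromo-6-hydroxy-4-methoxybenzaldehyde | COc1cc(O)c(C=O)c(Br)c1 | intermediate
3 | 2-bromo-4-methoxy-6-(triisopropylsilyloxy)benzaldehyde | COc1cc(Br)c(C=O)c(O[Si](C(C)C)(C(C)C)C(C)C)c1 | intermediate
4 | methyl 3-hydroxy-5-methoxybenzoate | COC(=O)c1cc(O)cc(OC)c1 | starting material
5 | methyl 3-methoxy-5-(triisopropylsilyloxy)benzoate | COC(=O)c1cc(OC)cc(O[Si](C(C)C)(C(C)C)C(C)C)c1 | intermediate
6 | [3-methoxy-5-(triisopropylsilyloxy)phenyl]methanol | OCc1cc(OC)cc(O[Si](C(C)C)(C(C)C)C(C)C)c1 | intermediate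
7 | 1-methoxy-3-(methoxymethyl)-5-(triisopropylsilyloxy)benzene | COCc1cc(OC)cc(O[Si](C(C)C)(C(C)C)C(C)C)c1 | intermediate
8 | 2-bromo-1-methoxy-3-(methoxymethyl)-5-(triisopropylsilyloxy)benzene | COCc1cc(O[Si](C(C)C)(C(C)C)C(C)C)cc(OC)c1Br | intermediate
9 | [2-methoxy-6-(methoxymethyl)-4-(triisopropylsilyloxy)phenyl]lithium (ring B aryllithium, formed in the flask) | [Li]c1c(COC)cc(O[Si](C(C)C)(C(C)C)C(C)C)cc1OC | intermediate
10 | rac-[2-bromo-4-methoxy-6-(triisopropylsilyloxy)phenyl][2-methoxy-6-(methoxymethyl)-4-(triisopropylsilyloxy)phenyl]methanol (racemic) | COCc1cc(O[Si](C(C)C)(C(C)C)C(C)C)cc(OC)c1C(O)c1c(Br)cc(OC)cc1O[Si](C(C)C)(C(C)C)C(C)C | intermediate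
11 | 2-{[2-bromo-4-methoxy-6-(triisopropylsilyloxy)phenyl]methyl}-1-methoxy-3-(methoxymethyl)-5-(triisopropylsilyloxy)benzene | COCc1cc(O[Si](C(C)C)(C(C)C)C(C)C)cc(OC)c1Cc1c(Br)cc(OC)cc1O[Si](C(C)C)(C(C)C)C(C)C | intermediate
12 | dimethyl malonate | COC(=O)CC(=O)OC | starting material
13 | lithio dimethyl malonate (formed in the flask) | [Li+].COC(=O)[CH-]C(=O)OC | intermediate
14 | ring A aryne: C4a–C8a didehydro form of 11 without HBr (formed in the flask) | COCc1cc(O[Si](C(C)C)(C(C)C)C(C)C)cc(OC)c1CC1=C(O[Si](C(C)C)(C(C)C)C(C)C)C=C(OC)C#C1 | intermediate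
15 | methyl 6-methoxy-2-(2-methoxy-2-oxoethyl)-3-{[2-methoxy-6-(methoxymethyl)-4-(triisopropylsilyloxy)phenyl]methyl}-4-(triisopropylsilyloxy)benzoate | COC(=O)Cc1c(Cc2c(COC)cc(O[Si](C(C)C)(C(C)C)C(C)C)cc2OC)c(O[Si](C(C)C)(C(C)C)C(C)C)cc(OC)c1C(=O)OC | intermediate
16 | 2-(carboxymethyl)-4-hydroxy-3-{[4-hydroxy-2-methoxy-6-(methoxymethyl)phenyl]methyl}-6-methoxybenzoic acid | COCc1cc(O)cc(OC)c1Cc1c(O)cc(OC)c(C(=O)O)c1CC(=O)O | intermediate
17 | 6-acetoxy-5-{[4-acetoxy-2-methoxy-6-(methoxymethyl)phenyl]methyl}-8-methoxyisochromane-1,3-dione (formed in the flask) | COCc1cc(OC(C)=O)cc(OC)c1Cc1c(OC(C)=O)cc(OC)c2C(=O)OC(=O)Cc12 | intermediate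
18 | 4-acetyl-6-acetoxy-5-{[4-acetoxy-2-methoxy-6-(methoxymethyl)phenyl]methyl}-8-methoxyisochromane-1,3-dione (largely enolized, formed in the flask) | COCc1cc(OC(C)=O)cc(OC)c1Cc1c(OC(C)=O)cc(OC)c2C(=O)OC(=O)C(C(C)=O)c12 | intermediate
19 | 4-hydroxy-3-{[4-hydroxy-2-methoxy-6-(methoxymethyl)phenyl]methyl}-6-methoxy-2-(2-oxopropyl)benzoic acid | COCc1cc(O)cc(OC)c1Cc1c(O)cc(OC)c(C(=O)O)c1CC(C)=O | intermediate
20 | 6-hydroxy-5-{[4-hydroxy-2-methoxy-6-(methoxymethyl)phenyl]methyl}-8-methoxy-3-methyl-1H-isochromen-1-one | COCc1cc(O)cc(OC)c1Cc1c(O)cc(OC)c2c(=O)oc(C)cc12 | target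

**Count**

Total: 12 steps. Longest linear sequence: 10 steps (4 to 20, steps 3 to 12).

**Steps most likely to fail**

Step 9. The aryne may be lost to several competing processes:
- deprotonation at C7 or at the diarylmethane CH2 instead of C8a;
- intramolecular capture by the ring B methoxy oxygen;
- simple arylation of the malonate without acyl transfer;
- attack at the less hindered C8a.

The fallback makes the two bonds one after the other and sets out from 11. LiN(i-Pr)2 in THF at −78 °C lithiates C8a, and the ortho-bromo aryllithium, kept cold so that LiBr is not lost, is trapped with methyl chloroformate. This should give methyl 2-bromo-6-methoxy-3-{[2-methoxy-6-(methoxymethyl)-4-(triisopropylsilyloxy)phenyl]methyl}-4-(triisopropylsilyloxy)benzoate F1. Cross-coupling of its C4a bromide with the Reformatsky reagent BrZnCH2CO2Me (Pd2(dba)3, XPhos, THF, 60 °C) then forms C4–C4a. The route is rejoined at 15.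

Step 7. Both partners carry two ortho substituents, so addition may be slow. That would leave time for bromine–lithium exchange at the bromide of 3 and for migration of the silyl group from the phenol oxygen to the new alkoxide. The fallback joins the rings by a benzylic cross-coupling and sets out from 3 and 8. NaBH4 in MeOH at 0 °C should reduce 3 to [2-bromo-4-methoxy-6-(triisopropylsilyloxy)phenyl]methanol F2. MeSO2Cl, Et3N and LiCl should convert it into 1-bromo-2-(chloromethyl)-5-methoxy-3-(triisopropylsilyloxy)benzene F3. Aryllithium 9, made from 8 as in step 7, is transmetalated with ZnCl2 to chloro[2-methoxy-6-(methoxymethyl)-4-(triisopropylsilyloxy)phenyl]zinc F4. A Negishi coupling with Pd(PPh3)4 in THF should then take place at the benzylic chloride, where oxidative addition is faster than at the hindered aryl bromide. The route is rejoined at 11, so the cation of step 8 is avoided as well.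

Step 11. C-acetylation at C4 may be slowed by the neighbouring C5 benzyl group. The anhydride may self-condense in pyridine, and the acetyl group may be lost by retro-Claisen cleavage during alkaline hydrolysis. The fallback builds the methyl ketone from the ester and sets out from 15. MeNH(OMe)·HCl with i-PrMgCl in THF at −20 °C should convert only the unhindered aliphatic ester into methyl 6-methoxy-2-{2-[methoxy(methyl)amino]-2-oxoethyl}-3-{[2-methoxy-6-(methoxymethyl)-4-(triisopropylsilyloxy)phenyl]methyl}-4-(triisopropylsilyloxy)benzoate F5. MeMgBr in THF at 0 °C should give methyl 6-methoxy-3-{[2-methoxy-6-(methoxymethyl)-4-(triisopropylsilyloxy)phenyl]methyl}-2-(2-oxopropyl)-4-(triisopropylsilyloxy)benzoate F6. TsOH·H2O in hot toluene should close the enol lactone with loss of methanol to 8-methoxy-5-{[2-methoxy-6-(methoxymethyl)-4-(triisopropylsilyloxy)phenyl]methyl}-3-methyl-6-(triisopropylsilyloxy)-1H-isochromen-1-one F7. Bu4NF buffered with AcOH in THF at 0 °C removes both silyl groups. The route is rejoined at 20.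

**Further compounds**

F1 | step 9 | methyl 2-bromo-6-methoxy-3-{[2-methoxy-6-(methoxymethyl)-4-(triisopropylsilyloxy)phenyl]methyl}-4-(triisopropylsilyloxy)benzoate | COCc1cc(O[Si](C(C)C)(C(C)C)C(C)C)cc(OC)c1Cc1c(Br)c(C(=O)OC)c(OC)cc1O[Si](C(C)C)(C(C)C)C(C)C
F2 | step 7 | [2-bromo-4-methoxy-6-(triisopropylsilyloxy)phenyl]methanol | COc1cc(Br)c(CO)c(O[Si](C(C)C)(C(C)C)C(C)C)c1
F3 | step 7 | 1-bromo-2-(chloromethyl)-5-methoxy-3-(triisopropylsilyloxy)benzene | COc1cc(Br)c(CCl)c(O[Si](C(C)C)(C(C)C)C(C)C)c1
F4 | step 7 | chloro[2-methoxy-6-(methoxymethyl)-4-(triisopropylsilyloxy)phenyl]zinc | Cl[Zn]c1c(COC)cc(O[Si](C(C)C)(C(C)C)C(C)C)cc1OC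
F5 | step 11 | methyl 6-methoxy-2-{2-[methoxy(methyl)amino]-2-oxoethyl}-3-{[2-methoxy-6-(methoxymethyl)-4-(triisopropylsilyloxy)phenyl]methyl}-4-(triisopropylsilyloxy)benzoate | CON(C)C(=O)Cc1c(Cc2c(COC)cc(O[Si](C(C)C)(C(C)C)C(C)C)cc2OC)c(O[Si](C(C)C)(C(C)C)C(C)C)cc(OC)c1C(=O)OC
F6 | step 11 | methyl 6-methoxy-3-{[2-methoxy-6-(methoxymethyl)-4-(triisopropylsilyloxy)phenyl]methyl}-2-(2-oxopropyl)-4-(triisopropylsilyloxy)benzoate | CC(=O)Cc1c(Cc2c(COC)cc(O[Si](C(C)C)(C(C)C)C(C)C)cc2OC)c(O[Si](C(C)C)(C(C)C)C(C)C)cc(OC)c1C(=O)OC
F7 | step 11 | 8-methoxy-5-{[2-methoxy-6-(methoxymethyl)-4-(triisopropylsilyloxy)phenyl]methyl}-3-methyl-6-(triisopropylsilyloxy)-1H-isochromen-1-one | COCc1cc(O[Si](C(C)C)(C(C)C)C(C)C)cc(OC)c1Cc1c(O[Si](C(C)C)(C(C)C)C(C)C)cc(OC)c2c(=O)oc(C)cc12
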